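(Readings and results stem from a simulated flask for an exercise; the scatter is artificial.)

Read the flask at 15 h and do not lean on any figure for 4.0 min until you have seen how the earlier runs were taken.

| setting | alder | cedar | flask |
|---|---|---|---|
| solid substrate | 0.30 M | 0.30 M | 0.30 M |
| other conformer | 0.015 M | 0.060 M | 0.0300 M |
| remark | run made earlier | run made earlier |  |
| time |  |  | 15 h |

| run | time / h | isomer of the product / % | target / % | solid substrate / % |
|---|---|---|---|---|
| alder | 1.33 | 3.1 | 0 | 93.8 |
| alder | 2.00 | 3.6 | 0.9 | 94.4 |
| alder | 3.00 | 3.9 | 1.0 | 94.8 |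
| alder | 4.00 | 4.2 | 1.4 | 92.5 |
| alder | 6.00 | 4.5 | 1.5 | 93.4 |
| alder | 10.0 | 5.8 | 0.8 | 92.1 |
| alder | 15.0 | 6.0 | 2.3 | 89.4 |
| cedar | 1.33 | 10.4 | 3.0 | 83.3 |
| cedar | 2.00 | 11.5 | 2.3 | 83.0 |
| cedar | 3.00 | 11.2 | 2.9 | 82.8 |
| cedar | 4.00 | 12.3 | 2.7 | 82.5 |
| cedar | 6.00 | 13.1 | 3.5 | 81.4 |
| cedar | 10.0 | 12.9 | 3.4 | 79.1 |
| cedar | 15.0 | 14.0 | 4.1 | 78.9 |

(readings scatter by 0.5 percentage points)

- solid substrate is a solid; its amount is given per volume of the solution
- what was read earlier has a scatter of 0.5 percentage points, one standard deviation
- at the start none of the solid substrate is in solution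

* ratio of isomer of the product to target at 4.0 min
* ratio of isomer of the product to target at 15 h

Alder and cedar hold the same solid substrate and differ in other conformer, so subtract alder from cedar at 15.0 h to leave what the extra other conformer gave. [isomer of the product] differs by 31.5 mM and [target] by 7.51 mM, which reads as 4.19 extra isomer of the product per extra target, the conformer mean, a selectivity factor averaged over the whole run. Add a third of each difference to alder, and expect in the flask at 15 h about 29.4 mM of isomer of the product and 9.75 mM of target, which is my ratio of 3.02. Leave the solid substrate at 0.30 M, since the subtraction needs it equal, and do not carry a mean to 4.0 min, since the earliest reading of either run stands at 1.33 h.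

The forecast gives 4.2 at 4.0 min and 3.3 at 15 h, the latter above mine, and holds that “product should come almost only from the conformer”.

The flask gives 17.8 at 4.0 min and 3.52 at 15 h.

    third conformer → third product (k = 0.648 h⁻¹)
    starting material ⇌ other conformer (K = 0.840, k = 7.17 h⁻¹)
    starting material → target (k = 0.908 h⁻¹)
    other conformer ⇌ third conformer (K = 8.78, k = 1.32 h⁻¹)
    solid substrate ⇌ starting material, rate k5*(cs5 - [starting material]) while solid is left; crystals form when [starting material] > cs5 (solubility = 28.0 mM, k = 0.0433 h⁻¹)
    other conformer ⇌ dormant form (K = 15.0, k = 0.0774 h⁻¹)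
    other conformer → isomer of the product (k = 4.36 h⁻¹)

Subtract the flask from its neighbour with 0.075 M of other conformer at 15 h, and the conformer mean comes to 4.57 against the 4.19 read from alder and cedar. At 4.0 min the ratio in the flask stands at 4.25 times the mean read from alder and cedar, and the neighbour flask also gives 17.8 at that time. The largest single effect on this early ratio is the falling back of other conformer to starting material, and starting material goes on to target: with that falling back taken away, the flask gives 3520 at 4.0 min.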